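Slowness shows first. Over the first 1.67 d the north-east run, charged with 13 mM, gains 1.91 mM d⁻¹ of target, and the east run, charged with 30 mM, gains 2.14 mM d⁻¹, an apparent zero-order rate.

the same everywhere: gas 1.6 mM (held)
- north-east: solid substrate 13 mM; run made earlier
- east: solid substrate 30 mM; run made earlier
- flask: solid substrate 20 mM; time 8.0 d

- north-east (time / d: target / %, solid product / %): 0.625: 6.3, 0.2; 1.67: 24.6, 0; 3.00: 43.9, 0; 5.00: 56.7, 3.2; 8.00: 60.5, 8.3; 10.0: 60.9, 7.3
- east (time / d: target / %, solid product / %): 1.67: 11.9, 0; 3.00: 20.4, 0; 5.00: 29.2, 3.8; 6.00: 34.2, 10.4; 8.00: 41.4, 17.8; 10.0: 45.1, 20.4

(scatter of a reading: 1 percentage point)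

- target is meant together with its solid product
- solid, in amounts per volume of the solution: solid substrate, solid product
- what was read earlier has a scatter of 1 percentage point, one standard deviation
- at the start none of the solid substrate is in solution
- at the start none of the gas is in solution
- dissolved substrate means what is dissolved; the solid is not counted in it

- the target and solid product together standing at 8.0 d, as a percentage of the solid substrate charged
- concentration of dissolved substrate in solution at 8.0 d, in percent of saturation

The time scales can be laid out from the shortest up. The first rung is crystals: both runs show no solid product at 3.00 d and show it at 5.00 d, and the east run holds 7.08 mM of target outside the solid at 8.00 d. Solid product is counted inside the target in the figure asked. The next rung is the reading at 8.0 d. The last rung is the filling time. The east run stands at 12.4 mM of target at 8.00 d, which gives the feed, the target standing in a well-charged flask per day of its run: 1.55 mM d⁻¹. Reckoned at that feed, the charge of the flask takes 12.9 d, longer than the 8.0 d it gets, and the reckoning here gives 62.1% for the flask, an estimate and no bound, since it supposes that the feed holds for the whole time.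

The forecast gives 66% (63% to 69%) and 15% of saturation (7% to 27%), holding that “the solid is just target that has crystallised”. Its figure lies above this estimate.

The flask gives 50.9% and 1.42% of saturation.

    solid substrate ⇌ dissolved substrate, rate k1*(cs1 - [dissolved substrate]) while solid is left; crystals form when [dissolved substrate] > cs1 (solubility = 12.0 mM, k = 0.0372 h⁻¹)
    dissolved substrate + reagent → target (k = 24.4 M⁻¹ h⁻¹)
    dissolved substrate + target → side product (k = 1.24 M⁻¹ h⁻¹)
    solid product ⇌ target, rate k4*(cs4 - [target]) while solid is left; crystals form when [target] > cs4 (solubility = 7.10 mM, k = 4.66 h⁻¹)
    gas ⇌ reagent, rate k5*(csat - [reagent]) (kL = 0.134 h⁻¹)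

The flask holds 10.2 mM of target at 8.0 d, below the 12.4 mM the feed gives, and its solid substrate stands at 0% by 4.00 d. The neighbour with 80 mM of solid substrate keeps 52.0% of it as solid and reads 16.2%, where the feed gives 15.5%. The flask is close to rest. At 80.0 d its target has gained 0.53 percentage points, its side product has gone from 48.3% to 48.6%, its dissolved substrate has gone from 0.850% to 0% of the charge, and its reagent has climbed from 1.53 mM to 1.60 mM.

(The readings were computed on assumed constants; noise was put on by code.)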